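Ask which charge of coupling partner leaves the most target in the flask at 8.0 min.

all flasks: substrate 0.050 M; fresh partner 0.0525 M
- Saturday's: coupling partner 0.033 M; run made earlier
- Monday's: coupling partner 0.54 M; run made earlier
- dawn: coupling partner 0.0250 M; time 8.0 min
- noon: coupling partner 0.0500 M; time 8.0 min
- winter: coupling partner 0.100 M; time 8.0 min
- dusk: coupling partner 0.200 M; time 8.0 min
- spring: coupling partner 0.400 M; time 8.0 min

| run | time / min | target / % |
|---|---|---|
| Saturday's | 0.500 | 0 |
| Saturday's | 1.33 | 0 |
| Saturday's | 2.50 | 5 |
| Saturday's | 4.00 | 3 |
| Monday's | 1.00 | 12 |
| Monday's | 2.00 | 19 |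
| Monday's | 3.00 | 16 |
| Monday's | 4.00 | 11 |

(scatter of a reading: 2 percentage points)

- "hardly changes" means that all values lie within two and a half points (for a concentration: within two and a half percent of the largest)

* [target] at the end for dawn, noon, winter, dusk, spring, in this order
* the shape of the row from first to last (hardly changes / rises all the way / falls, then rises / rises, then falls / falls all the way)

Read Monday first. Target climbs to 19% at 2.00 min and falls to 11% at 4.00 min, so it forms and is then consumed. Saturday, at 0.033 M, reads 3% at 4.00 min, against a scatter of 2 percentage points. So Saturday's small charge moves its flask slowly.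

Assume that coupling partner stays near its charge, so that making and consuming target are both pseudo-first-order. Then, with substrate and fresh partner as charged here, charge times peak time stays constant. Take Monday's product and divide it by 8.0 min: the charge reckoned to peak at the asked time is 0.135 M. On this assumption, a lower charge is still rising at that time, and a higher one is past its peak. Commit to a row that rises, then falls.

The weak link is the peak time, read from a grid with steps of 1.00 min. Reforge it. Lay a parabola through Monday's readings at 1.00 min, 2.00 min and 3.00 min. Its vertex, a reading with Monday's scatter, lies at 2.20 min, which gives 0.148 M. Call this c*, the turning charge: the charge whose target, on this assumption, peaks at the asked time. It lies above winter's 0.100 M and below dusk's 0.200 M. This reckoning gives a turn and no heights.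

The forecast gives heights: 0.0035 M, 0.006 M, 0.0085 M, 0.008 M, 0.004 M, with the shape rises, then falls. It stands highest at winter, on the view that “both steps scale with coupling partner”.

The flask gives 0.00357 M, 0.0106 M, 0.0235 M, 0.0174 M, 0.00537 M: rises, then falls. These steps stand behind it.

    coupling partner + target → over-reaction product (k = 0.0276 M⁻¹ s⁻¹)
    open intermediate + second intermediate → target (k = 0.0928 M⁻¹ s⁻¹)
    coupling partner + fresh partner → second intermediate (k = 0.278 M⁻¹ s⁻¹)
    substrate + coupling partner → open intermediate (k = 0.147 M⁻¹ s⁻¹)

The row turns at 0.12 M, below c*, and winter's 0.0235 M is 2.76 times the forecast's 0.0085 M. Now use c* on dusk. Multiply it by 8.0 min and divide by dusk's charge of 0.200 M: the reckoning puts dusk's peak at 5.92 min. Dusk holds target, in percent of the substrate charged, at 34.1% at 4.00 min and 34.8% at 8.00 min.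

The runs are calculated for substances that don't exist; scatter was added.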